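**Plan**
- The retrosynthesis first cuts the aryl ester C(=O)–O bond between the ring A carboxyl and the oxygen on C4 of ring B. In each ring it then cuts the aryl–CH2 bond of the 2-oxoheptyl chain at C6, together with a temporary enol-lactone C–O bond that holds ketone and acid as an isocoumarin.
- Enabling feature: in ring B the carboxyl-bearing carbon C1 lies between C2, which carries the methoxy group, and C6, the only ortho carbon with a hydrogen and the one that must bear the chain. A metal held by the C1 carboxylate can therefore reach only the C6–H bond. Ring A is analogous, with an ether oxygen on C2 and a hydrogen on C6.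
- Forward: each benzoic acid is coupled with the hexanoyl sulfoxonium ylide to a 3-pentylisocoumarin, the only ring made, which hydroxide reopens. Ring B is taken to its benzyl ester with a free 4-hydroxyl, ring A to its dioxolane-protected acid.
- The two halves are joined by esterification, then the ketal is hydrolysed and all benzyl groups are removed by hydrogenolysis.
- Stereochemistry: the target has no stereocentre and no stereogenic double bond, so nothing has to be set.

Key step: step 5

Assumption: the target is taken as the open bis(keto) acid as drawn, not as a lactol tautomer of either keto acid unit.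

**Route**

Step 1
Reactants: 1 methyl 2,4-dihydroxybenzoate
Product: 2 methyl 4-(benzyloxy)-2-hydroxybenzoate
Conditions: BnBr (1.05 equiv), K2CO3 (1.2 equiv), acetone, reflux
Reagents that add atoms: benzyl bromide, BrCc1ccccc1
Why: Williamson ether synthesis; the 2-hydroxyl is hydrogen-bonded to the ester carbonyl and stays protonated, so one equivalent of halide should alkylate only the 4-hydroxyl.

Step 2
Reactants: 2 methyl 4-(benzyloxy)-2-hydroxybenzoate
Product: 3 methyl 4-(benzyloxy)-2-methoxybenzoate
Conditions: MeI (3 equiv), K2CO3 (2 equiv), DMF, 50 °C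
Reagents that add atoms: iodomethane, CI
Why: Williamson O-methylation; the chelated phenol is ionised in warm DMF and captured by excess iodomethane.

Step 3
Reactants: 3 methyl 4-(benzyloxy)-2-methoxybenzoate
Product: 4 4-(benzyloxy)-2-methoxybenzoic acid
Conditions: NaOH, MeOH/THF/H2O, 65 °C; then 1 M HCl
Reagents that add atoms: sodium hydroxide, [Na+].[OH-]
Why: Saponification of a methyl benzoate with only one ortho substituent is unhindered, and both ethers are inert to hydroxide.

Step 4
Reactants: 5 trimethylsulfoxonium iodide; 6 hexanoyl chloride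
Product: 8 1-[dimethyl(oxo)-λ6-sulfanylidene]heptan-2-one, via dimethylsulfoxonium methylide 7 (not isolated)
Conditions: 5 (3 equiv), KOtBu (3 equiv), THF, reflux; then 6 (1 equiv), 0 °C → rt
Reagents that add atoms: none
Why: C-acylation of the Corey–Chaykovsky ylide; a second equivalent of methylide deprotonates the acylsulfoxonium salt to the stabilised β-keto ylide.

Step 5
Reactants: 4 4-(benzyloxy)-2-methoxybenzoic acid; 8 1-[dimethyl(oxo)-λ6-sulfanylidene]heptan-2-one
Product: 10 6-(benzyloxy)-8-methoxy-3-pentyl-1H-isochromen-1-one, via 4-(benzyloxy)-2-methoxy-6-(2-oxoheptyl)benzoic acid 9 (not isolated)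
Conditions: 8 (1.5 equiv, added in portions), [RuCl2(p-cymene)]2 (5 mol %), NaOAc (30 mol %), CF3CH2OH, 80 °C, N2
Reagents that add atoms: none
Why: The carboxylate of 4 binds the divalent ruthenium centre and, by acetate-assisted concerted metalation–deprotonation, delivers it to C6–H to give a five-membered ruthenacycle; ylide 8 then binds through carbon, loses dimethyl sulfoxide to a ruthenium carbene, and migratory insertion of the aryl group followed by protodemetalation forms the C6–CH2 bond of keto acid 9. The closest known reaction type is the carboxylate-directed C–H acylmethylation/annulation of benzoic acids with sulfoxonium ylides, a redox-neutral carbene-insertion form of chelation-assisted C–H alkylation. The pyranone ring closes by 6-exo-trig addition of the carboxyl oxygen to the ketone carbonyl, and loss of water from the lactol gives the C3=C4 enol lactone of 10. No stereocentre is formed. The step needs site selectivity between the two carbons ortho to the carboxyl, and the substrate fixes it: C2 carries the methoxy group, only C6 bears hydrogen, and C3 and C5 are out of reach of a five-membered metallacycle. Chemoselectivity for C–H insertion over insertion into the carboxyl O–H should be helped by keeping the acid on the metal as its carboxylate and by feeding 8 slowly.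

Step 6
Reactants: 10 6-(benzyloxy)-8-methoxy-3-pentyl-1H-isochromen-1-one
Product: 9 4-(benzyloxy)-2-methoxy-6-(2-oxoheptyl)benzoic acid
Conditions: KOH (3 equiv), THF/MeOH/H2O, 40 °C; then 1 M HCl to pH 3, 0 °C
Reagents that add atoms: potassium hydroxide, [K+].[OH-]
Why: Alkaline hydrolysis of the enol lactone (acyl substitution, the enolate leaving group tautomerises to the ketone); the carboxylate cannot reclose, and cold acidification should release the keto acid without dehydration.

Step 7
Reactants: 9 4-(benzyloxy)-2-methoxy-6-(2-oxoheptyl)benzoic acid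
Product: 11 4-hydroxy-2-methoxy-6-(2-oxoheptyl)benzoic acid
Conditions: H2 (1 atm), 10% Pd/C, EtOAc, rt
Reagents that add atoms: none
Why: Catalytic hydrogenolysis of the aryl benzyl ether; the ketone has alkyl groups on both sides, so neither it nor the acid should be reduced.

Step 8
Reactants: 11 4-hydroxy-2-methoxy-6-(2-oxoheptyl)benzoic acid
Product: 12 benzyl 4-hydroxy-2-methoxy-6-(2-oxoheptyl)benzoate
Conditions: BnBr (1.05 equiv), KHCO3 (1.2 equiv), DMF, rt
Reagents that add atoms: benzyl bromide, BrCc1ccccc1
Why: SN2 alkylation of the carboxylate; hydrogencarbonate ionises the acid but not the phenol, so the ester should form with the 4-hydroxyl left free.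

Step 9
Reactants: 1 methyl 2,4-dihydroxybenzoate
Product: 13 methyl 2,4-bis(benzyloxy)benzoate
Conditions: BnBr (2.4 equiv), K2CO3 (3 equiv), DMF, 70 °C
Reagents that add atoms: benzyl bromide, BrCc1ccccc1
Why: Double Williamson ether synthesis; excess halide in warm DMF also alkylates the chelated 2-hydroxyl.

Step 10
Reactants: 13 methyl 2,4-bis(benzyloxy)benzoate
Product: 14 2,4-bis(benzyloxy)benzoic acid
Conditions: NaOH, MeOH/THF/H2O, 65 °C; then 1 M HCl
Reagents that add atoms: sodium hydroxide, [Na+].[OH-]
Why: Saponification; benzyl ethers are stable to hydroxide.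

Step 11
Reactants: 14 2,4-bis(benzyloxy)benzoic acid; 8 1-[dimethyl(oxo)-λ6-sulfanylidene]heptan-2-one
Product: 16 6,8-bis(benzyloxy)-3-pentyl-1H-isochromen-1-one, via 2,4-bis(benzyloxy)-6-(2-oxoheptyl)benzoic acid 15 (not isolated)
Conditions: 8 (1.5 equiv, added in portions), [RuCl2(p-cymene)]2 (5 mol %), NaOAc (30 mol %), CF3CH2OH, 80 °C, N2
Reagents that add atoms: none
Why: The same carboxylate-directed C–H acylmethylation/annulation as in step 5; C2 is blocked by a benzyloxy group, so only C6–H can be metalated, and the keto acid closes 6-exo-trig and dehydrates to the isocoumarin.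

Step 12
Reactants: 16 6,8-bis(benzyloxy)-3-pentyl-1H-isochromen-1-one
Product: 18 prop-2-en-1-yl 2,4-bis(benzyloxy)-6-(2-oxoheptyl)benzoate, via potassium 2,4-bis(benzyloxy)-6-(2-oxoheptyl)benzoate 17 (not isolated)
Conditions: KOH (1.1 equiv), EtOH/H2O, 60 °C; evaporate; allyl bromide (1.5 equiv), DMF, rt
Reagents that add atoms: potassium hydroxide, [K+].[OH-]; allyl bromide, C=CCBr
Why: Hydroxide opening of the enol lactone followed by SN2 alkylation of the carboxylate; the free keto acid is never handled, and the allyl ester can later be removed without touching benzyl ethers.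

Step 13
Reactants: 18 prop-2-en-1-yl 2,4-bis(benzyloxy)-6-(2-oxoheptyl)benzoate
Product: 19 prop-2-en-1-yl 2,4-bis(benzyloxy)-6-[(2-pentyl-1,3-dioxolan-2-yl)methyl]benzoate
Conditions: Me3SiOCH2CH2OSiMe3 (3 equiv), Me3SiOTf (0.1 equiv), CH2Cl2, −78 → −20 °C; pyridine quench
Reagents that add atoms: 1,2-bis(trimethylsilyloxy)ethane, C[Si](C)(C)OCCO[Si](C)(C)C
Why: Noyori ketalisation; the aprotic, low-temperature conditions are driven by formation of hexamethyldisiloxane and should avoid the acid-promoted reclosure of the keto ester to the isocoumarin.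

Step 14
Reactants: 19 prop-2-en-1-yl 2,4-bis(benzyloxy)-6-[(2-pentyl-1,3-dioxolan-2-yl)methyl]benzoate
Product: 20 2,4-bis(benzyloxy)-6-[(2-pentyl-1,3-dioxolan-2-yl)methyl]benzoic acid
Conditions: Pd(PPh3)4 (5 mol %), morpholine (5 equiv), THF, rt; work-up at pH 5, 0 °C
Reagents that add atoms: none
Why: Tsuji–Trost deallylation; zerovalent palladium ionises the allyl ester to a π-allyl complex that morpholine traps, and steric hindrance at the ester carbonyl is irrelevant because that carbon is not attacked.

Step 15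
Reactants: 20 2,4-bis(benzyloxy)-6-[(2-pentyl-1,3-dioxolan-2-yl)methyl]benzoic acid; 12 benzyl 4-hydroxy-2-methoxy-6-(2-oxoheptyl)benzoate
Product: 21 benzyl 4-({2,4-bis(benzyloxy)-6-[(2-pentyl-1,3-dioxolan-2-yl)methyl]benzoyl}oxy)-2-methoxy-6-(2-oxoheptyl)benzoate
Conditions: DCC (1.2 equiv), DMAP (0.3 equiv), CH2Cl2, 0 °C → rt
Reagents that add atoms: none
Why: Steglich esterification; the ring A ketone is masked so the activated acyl group cannot be captured by its own enol, and the acylpyridinium should be taken by the only free hydroxyl, the ring B phenol.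

Step 16
Reactants: 21 benzyl 4-({2,4-bis(benzyloxy)-6-[(2-pentyl-1,3-dioxolan-2-yl)methyl]benzoyl}oxy)-2-methoxy-6-(2-oxoheptyl)benzoate
Product: 22 benzyl 4-{[2,4-bis(benzyloxy)-6-(2-oxoheptyl)benzoyl]oxy}-2-methoxy-6-(2-oxoheptyl)benzoate
Conditions: 2 M aq. HCl/THF (1:4), rt
Reagents that add atoms: water, O
Why: Acid-catalysed ketal hydrolysis; a dialkyl dioxolane is cleaved by dilute acid at room temperature, whereas the hindered aryl ester and the benzyl ester are not.

Step 17
Reactants: 22 benzyl 4-{[2,4-bis(benzyloxy)-6-(2-oxoheptyl)benzoyl]oxy}-2-methoxy-6-(2-oxoheptyl)benzoate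
Product: 23 arthonioic acid, 4-{[2,4-dihydroxy-6-(2-oxoheptyl)benzoyl]oxy}-2-methoxy-6-(2-oxoheptyl)benzoic acid
Conditions: H2 (1 atm), 10% Pd/C, EtOAc, rt
Reagents that add atoms: none
Why: Catalytic hydrogenolysis removes the two benzyl ethers and the benzyl ester under neutral conditions that should leave the aryl ester, the methyl ether and both ketones intact.

**Compound list**

1 | methyl 2,4-dihydroxybenzoate | COC(=O)c1ccc(O)cc1O | starting material
2 | methyl 4-(benzyloxy)-2-hydroxybenzoate | COC(=O)c1ccc(OCc2ccccc2)cc1O | intermediate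
3 | methyl 4-(benzyloxy)-2-methoxybenzoate | COC(=O)c1ccc(OCc2ccccc2)cc1OC | intermediate
4 | 4-(benzyloxy)-2-methoxybenzoic acid | COc1cc(OCc2ccccc2)ccc1C(=O)O | intermediate
5 | trimethylsulfoxonium iodide | C[S+](C)(C)=O.[I-] | starting material
6 | hexanoyl chloride | CCCCCC(=O)Cl | starting material
7 | dimethylsulfoxonium methylide | C[S+](C)(=O)[CH2-] | intermediate
8 | 1-[dimethyl(oxo)-λ6-sulfanylidene]heptan-2-one | CCCCCC(=O)C=S(C)(C)=O | intermediate
9 | 4-(benzyloxy)-2-methoxy-6-(2-oxoheptyl)benzoic acid | CCCCCC(=O)Cc1cc(OCc2ccccc2)cc(OC)c1C(=O)O | intermediate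
10 | 6-(benzyloxy)-8-methoxy-3-pentyl-1H-isochromen-1-one | CCCCCC1=Cc2cc(OCc3ccccc3)cc(OC)c2C(=O)O1 | intermediate
11 | 4-hydroxy-2-methoxy-6-(2-oxoheptyl)benzoic acid | CCCCCC(=O)Cc1cc(O)cc(OC)c1C(=O)O | intermediate
12 | benzyl 4-hydroxy-2-methoxy-6-(2-oxoheptyl)benzoate | CCCCCC(=O)Cc1cc(O)cc(OC)c1C(=O)OCc1ccccc1 | intermediate
13 | methyl 2,4-bis(benzyloxy)benzoate | COC(=O)c1ccc(OCc2ccccc2)cc1OCc1ccccc1 | intermediate
14 | 2,4-bis(benzyloxy)benzoic acid | OC(=O)c1ccc(OCc2ccccc2)cc1OCc1ccccc1 | intermediate
15 | 2,4-bis(benzyloxy)-6-(2-oxoheptyl)benzoic acid | CCCCCC(=O)Cc1cc(OCc2ccccc2)cc(OCc2ccccc2)c1C(=O)O | intermediate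
16 | 6,8-bis(benzyloxy)-3-pentyl-1H-isochromen-1-one | CCCCCC1=Cc2cc(OCc3ccccc3)cc(OCc3ccccc3)c2C(=O)O1 | intermediate
17 | potassium 2,4-bis(benzyloxy)-6-(2-oxoheptyl)benzoate | CCCCCC(=O)Cc1cc(OCc2ccccc2)cc(OCc2ccccc2)c1C(=O)[O-].[K+] | intermediate
18 | prop-2-en-1-yl 2,4-bis(benzyloxy)-6-(2-oxoheptyl)benzoate | CCCCCC(=O)Cc1cc(OCc2ccccc2)cc(OCc2ccccc2)c1C(=O)OCC=C | intermediate
19 | prop-2-en-1-yl 2,4-bis(benzyloxy)-6-[(2-pentyl-1,3-dioxolan-2-yl)methyl]benzoate | CCCCCC1(Cc2cc(OCc3ccccc3)cc(OCc3ccccc3)c2C(=O)OCC=C)OCCO1 | intermediate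
20 | 2,4-bis(benzyloxy)-6-[(2-pentyl-1,3-dioxolan-2-yl)methyl]benzoic acid | CCCCCC1(Cc2cc(OCc3ccccc3)cc(OCc3ccccc3)c2C(=O)O)OCCO1 | intermediate
21 | benzyl 4-({2,4-bis(benzyloxy)-6-[(2-pentyl-1,3-dioxolan-2-yl)methyl]benzoyl}oxy)-2-methoxy-6-(2-oxoheptyl)benzoate | CCCCCC(=O)Cc1cc(OC(=O)c2c(CC3(CCCCC)OCCO3)cc(OCc3ccccc3)cc2OCc2ccccc2)cc(OC)c1C(=O)OCc1ccccc1 | intermediate
22 | benzyl 4-{[2,4-bis(benzyloxy)-6-(2-oxoheptyl)benzoyl]oxy}-2-methoxy-6-(2-oxoheptyl)benzoate | CCCCCC(=O)Cc1cc(OC(=O)c2c(CC(=O)CCCCC)cc(OCc3ccccc3)cc2OCc2ccccc2)cc(OC)c1C(=O)OCc1ccccc1 | intermediate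
23 | arthonioic acid | CCCCCC(=O)Cc1cc(O)cc(O)c1C(=O)Oc1cc(CC(=O)CCCCC)c(C(=O)O)c(OC)c1 | target

**Summary**

Total step count: 17. Longest linear sequence: 10 steps (steps 1, 2, 3, 5, 6, 7, 8, 15, 16, 17).

Steps most likely to fail:

1. Step 5 (the same process threatens step 11). The ruthenium carbene may insert into the carboxyl O–H faster than the ring is metalated, giving the 2-oxoheptyl ester, or the electron-rich ortho-alkoxy acid may lose carbon dioxide at 80 °C. The fallback replaces C–H activation by lateral metalation of an ortho-toluate. It sets out from hexanoyl chloride 6 and commercial methyl 2,4-dihydroxy-6-methylbenzoate (COC(=O)c1c(C)cc(O)cc1O) and comes back to the route at keto acid 9, bypassing steps 5 and 6. Compound 6 is treated with MeNH(OMe)·HCl and K2CO3 in CH2Cl2/H2O at 0 °C to give N-methoxy-N-methylhexanamide F1. The toluate is benzylated at the 4-hydroxyl (BnBr, K2CO3, acetone, reflux) to methyl 4-(benzyloxy)-2-hydroxy-6-methylbenzoate F2, which is methylated (MeI, K2CO3, DMF, 50 °C) to methyl 4-(benzyloxy)-2-methoxy-6-methylbenzoate F3. The benzylic methyl of F3 is deprotonated with LiN(iPr)2 (2.2 equiv) in THF at −78 °C, and the anion is acylated by F1 and quenched with cold dilute HCl to give methyl 4-(benzyloxy)-2-methoxy-6-(2-oxoheptyl)benzoate F4. KOH in aqueous methanol at reflux, where the ketone enolate oxygen assists loss of methoxide from the hindered ester by way of isocoumarin 10, followed by cold acidification should convert F4 into 9.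

2. Step 15. Acyl transfer from the hindered O-acylisourea may be slow, so that it rearranges to the N-acylurea, or a dioxolane oxygen may attack the activated carbonyl and return the isocoumarin. The fallback uses a small, isolable acyl donor and a preformed phenoxide. It sets out from acid 20 and comes back to the route at depside 21. Compound 20 is converted with cyanuric fluoride and pyridine in CH2Cl2 at −10 °C into 2,4-bis(benzyloxy)-6-[(2-pentyl-1,3-dioxolan-2-yl)methyl]benzoyl fluoride F5, which is added to phenol 12 and Cs2CO3 in MeCN at room temperature to give 21.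

3. Step 16. Once the ring A ketone is free, acid may promote its enolisation and attack of the enol oxygen on the neighbouring aryl ester, which would expel the ring B phenol and cleave the depside. The fallback uses a ketal that is removed by hydrogenolysis, so no acid step follows the coupling. It sets out from allyl ester 18 and comes back to the route at target 23. Compound 18 is ketalised with 1,2-bis[(trimethylsilyloxy)methyl]benzene and catalytic Me3SiOTf in CH2Cl2 at −78 to −20 °C to prop-2-en-1-yl 2,4-bis(benzyloxy)-6-[(3-pentyl-1,5-dihydro-3H-2,4-benzodioxepin-3-yl)methyl]benzoate F6. Pd(PPh3)4 and morpholine in THF then release 2,4-bis(benzyloxy)-6-[(3-pentyl-1,5-dihydro-3H-2,4-benzodioxepin-3-yl)methyl]benzoic acid F7. DCC and DMAP in CH2Cl2 join F7 to phenol 12, giving benzyl 4-({2,4-bis(benzyloxy)-6-[(3-pentyl-1,5-dihydro-3H-2,4-benzodioxepin-3-yl)methyl]benzoyl}oxy)-2-methoxy-6-(2-oxoheptyl)benzoate F8. H2 over 10% Pd/C in EtOAc cleaves the benzyl ethers, the benzyl ester and one benzylic C–O bond of the ketal in one operation; the hemiketal so formed collapses to the ketone and gives 23.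

**Further compounds**

F1 | step 5 | N-methoxy-N-methylhexanamide | CCCCCC(=O)N(C)OC
F2 | step 5 | methyl 4-(benzyloxy)-2-hydroxy-6-methylbenzoate | COC(=O)c1c(C)cc(OCc2ccccc2)cc1O
F3 | step 5 | methyl 4-(benzyloxy)-2-methoxy-6-methylbenzoate | COC(=O)c1c(C)cc(OCc2ccccc2)cc1OC
F4 | step 5 | methyl 4-(benzyloxy)-2-methoxy-6-(2-oxoheptyl)benzoate | CCCCCC(=O)Cc1cc(OCc2ccccc2)cc(OC)c1C(=O)OC
F5 | step 15 | 2,4-bis(benzyloxy)-6-[(2-pentyl-1,3-dioxolan-2-yl)methyl]benzoyl fluoride | CCCCCC1(Cc2cc(OCc3ccccc3)cc(OCc3ccccc3)c2C(F)=O)OCCO1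
F6 | step 16 | prop-2-en-1-yl 2,4-bis(benzyloxy)-6-[(3-pentyl-1,5-dihydro-3H-2,4-benzodioxepin-3-yl)methyl]benzoate | CCCCCC1(Cc2cc(OCc3ccccc3)cc(OCc3ccccc3)c2C(=O)OCC=C)OCc2ccccc2CO1
F7 | step 16 | 2,4-bis(benzyloxy)-6-[(3-pentyl-1,5-dihydro-3H-2,4-benzodioxepin-3-yl)methyl]benzoic acid | CCCCCC1(Cc2cc(OCc3ccccc3)cc(OCc3ccccc3)c2C(=O)O)OCc2ccccc2CO1
F8 | step 16 | benzyl 4-({2,4-bis(benzyloxy)-6-[(3-pentyl-1,5-dihydro-3H-2,4-benzodioxepin-3-yl)methyl]benzoyl}oxy)-2-methoxy-6-(2-oxoheptyl)benzoate | CCCCCC(=O)Cc1cc(OC(=O)c2c(CC3(CCCCC)OCc4ccccc4CO3)cc(OCc3ccccc3)cc2OCc2ccccc2)cc(OC)c1C(=O)OCc1ccccc1
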